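**Retrosynthetic overview**

1. Target 35 ⇒ macrocyclic allylic alcohol 30 (C6 OTES, C9 OTBS, C12 methyl ester). The C3 ester, the C6/C12 γ-lactone and the free C9–OH are made last.
2. 30 ⇒ seco ynal 28 by a C3–C4 nickel-catalysed reductive ynal cyclisation. The feature used is the C3 carbinol on the E-trisubstituted C4(C15)=C5 olefin inside the ten-membered C1–C10 ring: it equals syn addition of H and the C3 aldehyde carbon across a C15–C4≡C5 methyl alkyne on C6.
3. 28 ⇒ C9 aldehyde 19 + Z-iodoalkene 22 (C9–C10 by Nozaki–Hiyama–Kishi coupling; C9 set by CBS reduction of the Z-enone).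
4. 19 ⇒ propynyl ketone 15 (C6 by Noyori reduction) ⇒ acid 9 (C7–C11 by Ireland–Claisen rearrangement of propanoate 6; chirality from (S)-but-3-en-2-ol).
5. Ring order: ten-membered carbocycle first (step 21), γ-lactone second (step 23).

Key step: step 21

Assumption: the SMILES is read as 3S,6S,7S,9S,11R with an (R)-2-methylbutanoate, 1(10)Z and 4E; germacrane numbering is used throughout (ring C1–C10, C11(C13)–C12 on C7, C14 on C10, C15 on C4).

**Route**

Step 1
Reactants: 1 but-3-en-1-ol
Product: 2 1-[(but-3-en-1-yloxy)methyl]-4-methoxybenzene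
Conditions: NaH, PMBCl, Bu4NI (cat.), THF–DMF, 0 °C → rt
Reagents that add atoms: 4-methoxybenzyl chloride, COc1ccc(CCl)cc1
Why: Williamson etherification of the primary alkoxide with the benzylic chloride is fast and leaves the terminal olefin untouched.

Step 2
Reactants: 3 (S)-but-3-en-2-ol; 4 propionyl chloride
Product: 5 (S)-but-3-en-2-yl propanoate
Conditions: pyridine, DMAP (cat.), CH2Cl2, 0 °C
Reagents that add atoms: none
Why: O-acylation with the acid chloride (nucleophilic acyl substitution) occurs at oxygen with retention, so the (S) centre that will steer the rearrangement is carried through.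

Step 3
Reactants: 5 (S)-but-3-en-2-yl propanoate; 2 1-[(but-3-en-1-yloxy)methyl]-4-methoxybenzene (2.5 equiv)
Product: 6 (2S,3E)-6-[(4-methoxybenzyl)oxy]hex-3-en-2-yl propanoate
Conditions: Grubbs II (3 mol%), CH2Cl2, 40 °C
Reagents that add atoms: none
Why: Olefin cross-metathesis between a freely dimerising terminal alkene in excess and the slower allylic ester should give mainly the E cross product and does not touch the allylic stereocentre.

Step 4
Reactants: 6 (2S,3E)-6-[(4-methoxybenzyl)oxy]hex-3-en-2-yl propanoate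
Product: 9 (2R,3R,4E)-3-{2-[(4-methoxybenzyl)oxy]ethyl}-2-methylhex-4-enoic acid, via silyl ketene acetal 7 (not isolated), via trimethylsilyl ester 8 (not isolated)
Conditions: LDA, THF, −78 °C; TMSCl–Et3N, −78 °C → rt, then 50 °C; aq. citric acid work-up
Reagents that add atoms: none
Why: Ireland–Claisen rearrangement: LDA in THF gives the (E)-silyl ketene acetal 7, which rearranges through a chair with the carbinol methyl and the C8 chain equatorial, so the (S) carbinol centre is transferred to C7 and C11 (2R,3R, anti) and the new olefin is E, the silyl ester 8 being hydrolysed on work-up.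

Step 5
Reactants: 9 (2R,3R,4E)-3-{2-[(4-methoxybenzyl)oxy]ethyl}-2-methylhex-4-enoic acid
Product: 10 methyl (2R,3R,4E)-3-{2-[(4-methoxybenzyl)oxy]ethyl}-2-methylhex-4-enoate
Conditions: TMSCHN2, MeOH–toluene, 0 °C → rt
Reagents that add atoms: trimethylsilyldiazomethane, C[Si](C)(C)C=[N+]=[N-]
Why: Esterification of the acid with trimethylsilyldiazomethane in methanol is neutral and should not epimerise C11.

Step 6
Reactants: 10 methyl (2R,3R,4E)-3-{2-[(4-methoxybenzyl)oxy]ethyl}-2-methylhex-4-enoate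
Product: 12 methyl (2R,3S)-3-formyl-5-[(4-methoxybenzyl)oxy]-2-methylpentanoate, via diol 11 (not isolated)
Conditions: OsO4 (2 mol%), NaIO4, 2,6-lutidine, dioxane–H2O, rt
Reagents that add atoms: osmium tetroxide, O=[Os](=O)(=O)=O; sodium periodate, [Na+].[O-]I(=O)(=O)=O
Why: Lemieux–Johnson cleavage (catalytic dihydroxylation, periodate scission of diol 11) converts the only olefin into the C6 aldehyde, the lutidine buffer protecting the α-centre C7 and the PMB arene being spared as it might not be by ozone.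

Step 7
Reactants: 12 methyl (2R,3S)-3-formyl-5-[(4-methoxybenzyl)oxy]-2-methylpentanoate; 13 1-propynylmagnesium bromide
Product: 14 methyl (2R,3S)-3-(1-hydroxybut-2-yn-1-yl)-5-[(4-methoxybenzyl)oxy]-2-methylpentanoate (both carbinol epimers)
Conditions: THF, −78 °C; sat. aq. NH4Cl at −78 °C
Reagents that add atoms: none
Why: Grignard 1,2-addition of the alkynyl nucleophile is far faster at the aldehyde than at the methyl ester at −78 °C, the C6 configuration being irrelevant because step 8 erases it, and the cold quench keeps the γ-alkoxide from closing onto the ester.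

Step 8
Reactants: 14 methyl (2R,3S)-3-(1-hydroxybut-2-yn-1-yl)-5-[(4-methoxybenzyl)oxy]-2-methylpentanoate
Product: 15 methyl (2R,3S)-3-(but-2-ynoyl)-5-[(4-methoxybenzyl)oxy]-2-methylpentanoate
Conditions: Dess–Martin periodinane, NaHCO3, CH2Cl2, 0 °C → rt
Reagents that add atoms: none
Why: Dess–Martin oxidation under bicarbonate buffer should give the propynyl ketone without epimerising C7 or touching the PMB ether.

Step 9
Reactants: 15 methyl (2R,3S)-3-(but-2-ynoyl)-5-[(4-methoxybenzyl)oxy]-2-methylpentanoate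
Product: 16 methyl (2R,3S)-3-[(1S)-1-hydroxybut-2-yn-1-yl]-5-[(4-methoxybenzyl)oxy]-2-methylpentanoate
Conditions: Ru[(S,S)-TsDPEN](p-cymene) (5 mol%, base-free), i-PrOH, rt
Reagents that add atoms: none
Why: Noyori asymmetric transfer hydrogenation of an alkynyl ketone is reagent-controlled: the (S,S)-TsDPEN–Ru hydride treats the alkynyl group like an aryl group and should deliver hydride to give the (6S) propargylic alcohol irrespective of the C7 centre, under neutral conditions that spare ynone and ester.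

Step 10
Reactants: 16 methyl (2R,3S)-3-[(1S)-1-hydroxybut-2-yn-1-yl]-5-[(4-methoxybenzyl)oxy]-2-methylpentanoate
Product: 17 methyl (2R,3S)-5-[(4-methoxybenzyl)oxy]-2-methyl-3-[(1S)-1-(triethylsilyloxy)but-2-yn-1-yl]pentanoate
Conditions: TESCl, imidazole, DMF, 0 °C (crude 16 used at once)
Reagents that add atoms: chlorotriethylsilane, CC[Si](Cl)(CC)CC
Why: Silylation of the secondary propargylic alcohol, run directly on the crude alcohol, blocks the γ-hydroxy ester against lactonisation until the ten-membered ring is closed.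

Step 11
Reactants: 17 methyl (2R,3S)-5-[(4-methoxybenzyl)oxy]-2-methyl-3-[(1S)-1-(triethylsilyloxy)but-2-yn-1-yl]pentanoate
Product: 18 methyl (2R,3S)-5-hydroxy-2-methyl-3-[(1S)-1-(triethylsilyloxy)but-2-yn-1-yl]pentanoate
Conditions: DDQ, CH2Cl2–pH 7 buffer, 0 °C
Reagents that add atoms: none
Why: Oxidative PMB cleavage by DDQ (hydride abstraction, hydrolysis of the oxocarbenium ion) in buffered wet dichloromethane leaves the TES ether, the alkyne and the ester intact.

Step 12
Reactants: 18 methyl (2R,3S)-5-hydroxy-2-methyl-3-[(1S)-1-(triethylsilyloxy)but-2-yn-1-yl]pentanoate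
Product: 19 methyl (2R,3S)-2-methyl-5-oxo-3-[(1S)-1-(triethylsilyloxy)but-2-yn-1-yl]pentanoate
Conditions: Dess–Martin periodinane, NaHCO3, CH2Cl2, 0 °C → rt
Reagents that add atoms: none
Why: Dess–Martin oxidation of the primary alcohol gives the C9 aldehyde, which has no α-stereocentre to lose, before the δ-hydroxy ester can lactonise.

Step 13
Reactants: 20 3-[(4-methoxybenzyl)oxy]propan-1-ol
Product: 21 3-[(4-methoxybenzyl)oxy]propanal
Conditions: Dess–Martin periodinane, NaHCO3, CH2Cl2, 0 °C → rt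
Reagents that add atoms: none
Why: Dess–Martin oxidation of a primary alcohol to the aldehyde is routine and avoids over-oxidation.

Step 14
Reactants: 21 3-[(4-methoxybenzyl)oxy]propanal
Product: 22 1-({[(3Z)-4-iodopent-3-en-1-yl]oxy}methyl)-4-methoxybenzene
Conditions: EtPPh3I, n-BuLi, THF, 0 °C → rt; I2, −78 °C; NaHMDS, −78 → −20 °C; then 21, −78 °C → rt
Reagents that add atoms: ethyltriphenylphosphonium iodide, CC[P+](c1ccccc1)(c1ccccc1)c1ccccc1.[I-]; iodine, II
Why: Stork–Zhao–Wittig olefination: the α-iodo ylide made in the flask reacts with the aldehyde under kinetic control to give the Z-2-iodoalkene (iodine cis to the chain), which fixes the Z geometry of C1=C10.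

Step 15
Reactants: 19 methyl (2R,3S)-2-methyl-5-oxo-3-[(1S)-1-(triethylsilyloxy)but-2-yn-1-yl]pentanoate; 22 1-({[(3Z)-4-iodopent-3-en-1-yl]oxy}methyl)-4-methoxybenzene
Product: 23 methyl (2R,3S,5RS,6Z)-5-hydroxy-9-[(4-methoxybenzyl)oxy]-2,6-dimethyl-3-[(1S)-1-(triethylsilyloxy)but-2-yn-1-yl]non-6-enoate (both C9 epimers)
Conditions: CrCl2 (4 equiv), NiCl2 (2 mol%), DMSO, rt
Reagents that add atoms: none
Why: Nozaki–Hiyama–Kishi coupling forms the alkenylchromium(III) species with retention of olefin geometry and adds it chemoselectively to the aldehyde in the presence of ester, internal alkyne and silyl ether, the C9 epimer ratio being irrelevant since step 16 erases it.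

Step 16
Reactants: 23 methyl (2R,3S,5RS,6Z)-5-hydroxy-9-[(4-methoxybenzyl)oxy]-2,6-dimethyl-3-[(1S)-1-(triethylsilyloxy)but-2-yn-1-yl]non-6-enoate
Product: 24 methyl (2R,3S,6Z)-9-[(4-methoxybenzyl)oxy]-2,6-dimethyl-5-oxo-3-[(1S)-1-(triethylsilyloxy)but-2-yn-1-yl]non-6-enoate
Conditions: Dess–Martin periodinane, NaHCO3, CH2Cl2, 0 °C
Reagents that add atoms: none
Why: Dess–Martin oxidation of the allylic alcohol gives the Z-enone under neutral buffered conditions that should not isomerise the α-methyl Z-olefin.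

Step 17
Reactants: 24 methyl (2R,3S,6Z)-9-[(4-methoxybenzyl)oxy]-2,6-dimethyl-5-oxo-3-[(1S)-1-(triethylsilyloxy)but-2-yn-1-yl]non-6-enoate
Product: 25 methyl (2R,3S,5S,6Z)-5-hydroxy-9-[(4-methoxybenzyl)oxy]-2,6-dimethyl-3-[(1S)-1-(triethylsilyloxy)but-2-yn-1-yl]non-6-enoate
Conditions: (R)-Me-CBS (1.0 equiv), catecholborane, toluene, −78 °C
Reagents that add atoms: none
Why: Corey–Bakshi–Shibata reduction: the (R)-oxazaborolidine binds the ketone with the α-methylalkenyl group as the large substituent and should deliver hydride to give the (9S) allylic alcohol by reagent control, catecholborane at low temperature leaving alkyne and olefin alone.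

Step 18
Reactants: 25 methyl (2R,3S,5S,6Z)-5-hydroxy-9-[(4-methoxybenzyl)oxy]-2,6-dimethyl-3-[(1S)-1-(triethylsilyloxy)but-2-yn-1-yl]non-6-enoate
Product: 26 methyl (2R,3S,5S,6Z)-5-(tert-butyldimethylsilyloxy)-9-[(4-methoxybenzyl)oxy]-2,6-dimethyl-3-[(1S)-1-(triethylsilyloxy)but-2-yn-1-yl]non-6-enoate
Conditions: TBSOTf, 2,6-lutidine, CH2Cl2, −78 → 0 °C
Reagents that add atoms: tert-butyldimethylsilyl triflate, CC(C)(C)[Si](C)(C)OS(=O)(=O)C(F)(F)F
Why: Silylation of the hindered allylic alcohol with the silyl triflate and lutidine is fast at low temperature and tolerates TES and PMB ethers.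

Step 19
Reactants: 26 methyl (2R,3S,5S,6Z)-5-(tert-butyldimethylsilyloxy)-9-[(4-methoxybenzyl)oxy]-2,6-dimethyl-3-[(1S)-1-(triethylsilyloxy)but-2-yn-1-yl]non-6-enoate
Product: 27 methyl (2R,3S,5S,6Z)-5-(tert-butyldimethylsilyloxy)-9-hydroxy-2,6-dimethyl-3-[(1S)-1-(triethylsilyloxy)but-2-yn-1-yl]non-6-enoate
Conditions: DDQ, CH2Cl2–pH 7 buffer, 0 °C
Reagents that add atoms: none
Why: Oxidative PMB cleavage by DDQ under buffered conditions frees the C3 primary alcohol while both silyl ethers, the olefin and the alkyne stay in place.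

Step 20
Reactants: 27 methyl (2R,3S,5S,6Z)-5-(tert-butyldimethylsilyloxy)-9-hydroxy-2,6-dimethyl-3-[(1S)-1-(triethylsilyloxy)but-2-yn-1-yl]non-6-enoate
Product: 28 methyl (2R,3S,5S,6Z)-5-(tert-butyldimethylsilyloxy)-2,6-dimethyl-9-oxo-3-[(1S)-1-(triethylsilyloxy)but-2-yn-1-yl]non-6-enoate (seco ynal)
Conditions: Dess–Martin periodinane, NaHCO3, CH2Cl2, 0 °C; short buffered filtration, used at once
Reagents that add atoms: none
Why: Dess–Martin oxidation of the homoallylic alcohol under bicarbonate buffer gives the β,γ-unsaturated aldehyde, and immediate use without chromatography keeps the C1=C10 olefin from moving into conjugation.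

Step 21
Reactants: 28 seco ynal (C3 aldehyde, C4≡C5 methyl alkyne, C6 OTES, C9 OTBS, C12 methyl ester)
Product: 30 methyl (2R)-2-[(1S,2S,3E,5S,7Z,9S)-9-(tert-butyldimethylsilyloxy)-5-hydroxy-4,8-dimethyl-2-(triethylsilyloxy)cyclodeca-3,7-dien-1-yl]propanoate, via diethylborinate 29 (not isolated)
Conditions: Ni(cod)2 (20 mol%), PBu3 (40 mol%), Et3B (3 equiv), degassed toluene, 60 °C, 28 added over 8 h (final 3 mM); aq. NaHCO3 work-up
Reagents that add atoms: none
Why: Proposed new method: Ni(0)–PBu3 binds the C3 aldehyde and the C4≡C5 alkyne and couples them oxidatively to an oxanickelacyclopentene with C3 bonded to C4 and nickel on C5; ethyl transfer from Et3B, β-hydride elimination (ethene) and C5–H reductive elimination then put hydrogen on C5 cis to C3, which is the E olefin, and leave the O–BEt2 ether 29 that the work-up hydrolyses. The closest known reaction type is the Ni-catalysed reductive macrocyclisation of ynals to endocyclic E-allylic alcohols, known for rings of twelve and more members; a ten-membered closure containing a second olefin has not been shown, hence the label. The ring closes in the endo mode with respect to the alkyne (10-endo-dig: C3 attacks the distal carbon C4, so both C4 and C5 become ring atoms). C3 (S) is controlled by the substrate: the C3–O bond must lie in the nickelacycle plane, C6–H is expected to turn toward the ligated nickel so that C7 and OTES straddle that plane, and the tether running from C7 over one face of the nascent E-olefin then brings C2 onto the C7 face, which with 6S is the 3S arrangement. The step needs endo regiochemistry and ring closure ahead of oligomerisation: the small phosphine together with the size gap between the C15 methyl and the branched C6 carbon sends the aldehyde to C4 (exo closure would also demand a nine-membered ring), and the Z-C1=C10 olefin plus the C7 branch bend the chain so that slow addition at high dilution should suffice. If the substrate bias at C3 proves weak, a chiral monophosphine of the matched hand is the element to vary.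

Step 22
Reactants: 30 macrocyclic allylic alcohol; 31 (R)-2-methylbutanoic acid
Product: 32 C3 (R)-2-methylbutanoate of 30 (C6 OTES, C9 OTBS, C12 methyl ester retained)
Conditions: DCC, DMAP (0.2 equiv), CH2Cl2, 0 °C → rt
Reagents that add atoms: none
Why: Steglich esterification (carbodiimide activation, DMAP acyl transfer) acylates the only free hydroxyl with retention at C3, and low temperature with little DMAP should keep the α-centre of the acid intact.

Step 23
Reactants: 32 C3 (R)-2-methylbutanoate of 30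
Product: 34 (3S,6S,7S,9S,11R)-9-(tert-butyldimethylsilyloxy)-3-[(2R)-2-methylbutanoyloxy]germacra-1(10)Z,4E-dien-12,6-olide, via hydroxy ester 33 (not isolated)
Conditions: PPTS (0.3 equiv), MeOH–CH2Cl2, 0 °C → rt; then solvent exchange, PPTS, toluene, 40 °C
Reagents that add atoms: none
Why: Acid-catalysed methanolysis removes the secondary TES ether but not the TBS ether, and the freed C6–OH of 33 closes onto the methyl ester (intramolecular transesterification, 5-exo-trig) to the trans-fused γ-lactone while C9–O is still silylated and cannot compete.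

Step 24
Reactants: 34 9-O-TBS lactone
Product: 35 (3S,6S,7S,9S,11R)-9-hydroxy-3-[(2R)-2-methylbutanoyloxy]germacra-1(10)Z,4E-dien-12,6-olide (CNP0276536.1)
Conditions: HF·pyridine, pyridine, THF, 0 °C → rt
Reagents that add atoms: none
Why: Fluoride-mediated desilylation with pyridine-buffered HF·pyridine cleaves the remaining allylic TBS ether without acid strong enough to ionise the allylic esters or to trigger transannular cyclisation of the 1(10),4-diene.

**Compound list**

1 | but-3-en-1-ol | C=CCCO | starting material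
2 | 1-[(but-3-en-1-yloxy)methyl]-4-methoxybenzene | C=CCCOCc1ccc(OC)cc1 | intermediate
3 | (S)-but-3-en-2-ol | C[C@H](O)C=C | starting material
4 | propionyl chloride | CCC(Cl)=O | starting material
5 | (S)-but-3-en-2-yl propanoate | CCC(=O)O[C@@H](C)C=C | intermediate
6 | (2S,3E)-6-[(4-methoxybenzyl)oxy]hex-3-en-2-yl propanoate | CCC(=O)O[C@@H](C)/C=C/CCOCc1ccc(OC)cc1 | intermediate
7 | (E)-O-trimethylsilyl ketene acetal of 6 (methyl cis to the allylic oxygen) | C/C=C(/O[Si](C)(C)C)O[C@@H](C)/C=C/CCOCc1ccc(OC)cc1 | intermediate (not isolated)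
8 | trimethylsilyl (2R,3R,4E)-3-{2-[(4-methoxybenzyl)oxy]ethyl}-2-methylhex-4-enoate | COc1ccc(COCC[C@H](/C=C/C)[C@@H](C)C(=O)O[Si](C)(C)C)cc1 | intermediate (not isolated)
9 | (2R,3R,4E)-3-{2-[(4-methoxybenzyl)oxy]ethyl}-2-methylhex-4-enoic acid | COc1ccc(COCC[C@H](/C=C/C)[C@@H](C)C(=O)O)cc1 | intermediate
10 | methyl (2R,3R,4E)-3-{2-[(4-methoxybenzyl)oxy]ethyl}-2-methylhex-4-enoate | COc1ccc(COCC[C@H](/C=C/C)[C@@H](C)C(=O)OC)cc1 | intermediate
11 | 4,5-diol of 10 (syn-diol, diastereomers) | COc1ccc(COCC[C@H](C(O)C(C)O)[C@@H](C)C(=O)OC)cc1 | intermediate (not isolated)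
12 | methyl (2R,3S)-3-formyl-5-[(4-methoxybenzyl)oxy]-2-methylpentanoate | COc1ccc(COCC[C@H](C=O)[C@@H](C)C(=O)OC)cc1 | intermediate
13 | 1-propynylmagnesium bromide | CC#C[Mg]Br | starting material
14 | methyl (2R,3S)-3-(1-hydroxybut-2-yn-1-yl)-5-[(4-methoxybenzyl)oxy]-2-methylpentanoate (C6 epimers) | COc1ccc(COCC[C@H](C(O)C#CC)[C@@H](C)C(=O)OC)cc1 | intermediate
15 | methyl (2R,3S)-3-(but-2-ynoyl)-5-[(4-methoxybenzyl)oxy]-2-methylpentanoate | COc1ccc(COCC[C@H](C(=O)C#CC)[C@@H](C)C(=O)OC)cc1 | intermediate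
16 | methyl (2R,3S)-3-[(1S)-1-hydroxybut-2-yn-1-yl]-5-[(4-methoxybenzyl)oxy]-2-methylpentanoate | COc1ccc(COCC[C@H]([C@@H](C#CC)O)[C@@H](C)C(=O)OC)cc1 | intermediate
17 | methyl (2R,3S)-5-[(4-methoxybenzyl)oxy]-2-methyl-3-[(1S)-1-(triethylsilyloxy)but-2-yn-1-yl]pentanoate | COc1ccc(COCC[C@H]([C@@H](C#CC)O[Si](CC)(CC)CC)[C@@H](C)C(=O)OC)cc1 | intermediate
18 | methyl (2R,3S)-5-hydroxy-2-methyl-3-[(1S)-1-(triethylsilyloxy)but-2-yn-1-yl]pentanoate | OCC[C@H]([C@@H](C#CC)O[Si](CC)(CC)CC)[C@@H](C)C(=O)OC | intermediate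
19 | methyl (2R,3S)-2-methyl-5-oxo-3-[(1S)-1-(triethylsilyloxy)but-2-yn-1-yl]pentanoate | O=CC[C@H]([C@@H](C#CC)O[Si](CC)(CC)CC)[C@@H](C)C(=O)OC | intermediate
20 | 3-[(4-methoxybenzyl)oxy]propan-1-ol | COc1ccc(COCCCO)cc1 | starting material
21 | 3-[(4-methoxybenzyl)oxy]propanal | COc1ccc(COCCC=O)cc1 | intermediate
22 | 1-({[(3Z)-4-iodopent-3-en-1-yl]oxy}methyl)-4-methoxybenzene | COc1ccc(COCC/C=C(/C)I)cc1 | intermediate
23 | methyl (2R,3S,5RS,6Z)-5-hydroxy-9-[(4-methoxybenzyl)oxy]-2,6-dimethyl-3-[(1S)-1-(triethylsilyloxy)but-2-yn-1-yl]non-6-enoate (C9 epimers) | COc1ccc(COCC/C=C(/C)C(O)C[C@H]([C@@H](C#CC)O[Si](CC)(CC)CC)[C@@H](C)C(=O)OC)cc1 | intermediate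
24 | methyl (2R,3S,6Z)-9-[(4-methoxybenzyl)oxy]-2,6-dimethyl-5-oxo-3-[(1S)-1-(triethylsilyloxy)but-2-yn-1-yl]non-6-enoate | COc1ccc(COCC/C=C(/C)C(=O)C[C@H]([C@@H](C#CC)O[Si](CC)(CC)CC)[C@@H](C)C(=O)OC)cc1 | intermediate
25 | methyl (2R,3S,5S,6Z)-5-hydroxy-9-[(4-methoxybenzyl)oxy]-2,6-dimethyl-3-[(1S)-1-(triethylsilyloxy)but-2-yn-1-yl]non-6-enoate | COc1ccc(COCC/C=C(/C)[C@@H](O)C[C@H]([C@@H](C#CC)O[Si](CC)(CC)CC)[C@@H](C)C(=O)OC)cc1 | intermediate
26 | methyl (2R,3S,5S,6Z)-5-(tert-butyldimethylsilyloxy)-9-[(4-methoxybenzyl)oxy]-2,6-dimethyl-3-[(1S)-1-(triethylsilyloxy)but-2-yn-1-yl]non-6-enoate | COc1ccc(COCC/C=C(/C)[C@@H](O[Si](C)(C)C(C)(C)C)C[C@H]([C@@H](C#CC)O[Si](CC)(CC)CC)[C@@H](C)C(=O)OC)cc1 | intermediate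
27 | methyl (2R,3S,5S,6Z)-5-(tert-butyldimethylsilyloxy)-9-hydroxy-2,6-dimethyl-3-[(1S)-1-(triethylsilyloxy)but-2-yn-1-yl]non-6-enoate | OCC/C=C(/C)[C@@H](O[Si](C)(C)C(C)(C)C)C[C@H]([C@@H](C#CC)O[Si](CC)(CC)CC)[C@@H](C)C(=O)OC | intermediate
28 | methyl (2R,3S,5S,6Z)-5-(tert-butyldimethylsilyloxy)-2,6-dimethyl-9-oxo-3-[(1S)-1-(triethylsilyloxy)but-2-yn-1-yl]non-6-enoate (seco ynal) | O=CC/C=C(/C)[C@@H](O[Si](C)(C)C(C)(C)C)C[C@H]([C@@H](C#CC)O[Si](CC)(CC)CC)[C@@H](C)C(=O)OC | intermediate
29 | O-diethylboryl ether of 30 at C3 | CCB(CC)O[C@H]1C/C=C(/C)[C@@H](O[Si](C)(C)C(C)(C)C)C[C@@H]([C@@H](C)C(=O)OC)[C@@H](/C=C/1C)O[Si](CC)(CC)CC | intermediate (not isolated)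
30 | methyl (2R)-2-[(1S,2S,3E,5S,7Z,9S)-9-(tert-butyldimethylsilyloxy)-5-hydroxy-4,8-dimethyl-2-(triethylsilyloxy)cyclodeca-3,7-dien-1-yl]propanoate | O[C@H]1C/C=C(/C)[C@@H](O[Si](C)(C)C(C)(C)C)C[C@@H]([C@@H](C)C(=O)OC)[C@@H](/C=C/1C)O[Si](CC)(CC)CC | intermediate
31 | (R)-2-methylbutanoic acid | CC[C@@H](C)C(=O)O | starting material
32 | C3 (R)-2-methylbutanoate of 30 (6-OTES, 9-OTBS, methyl ester) | CC[C@@H](C)C(=O)O[C@H]1C/C=C(/C)[C@@H](O[Si](C)(C)C(C)(C)C)C[C@@H]([C@@H](C)C(=O)OC)[C@@H](/C=C/1C)O[Si](CC)(CC)CC | intermediate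
33 | 6-hydroxy methyl ester from 32 (TES removed, 9-OTBS) | CC[C@@H](C)C(=O)O[C@H]1C/C=C(/C)[C@@H](O[Si](C)(C)C(C)(C)C)C[C@@H]([C@@H](C)C(=O)OC)[C@@H](/C=C/1C)O | intermediate (not isolated)
34 | (3S,6S,7S,9S,11R)-9-(tert-butyldimethylsilyloxy)-3-[(2R)-2-methylbutanoyloxy]germacra-1(10)Z,4E-dien-12,6-olide | CC[C@@H](C)C(=O)O[C@H]1C/C=C(/C)[C@@H](O[Si](C)(C)C(C)(C)C)C[C@@H]2[C@@H](/C=C/1C)OC(=O)[C@@H]2C | intermediate
35 | (3S,6S,7S,9S,11R)-9-hydroxy-3-[(2R)-2-methylbutanoyloxy]germacra-1(10)Z,4E-dien-12,6-olide | CC[C@@H](C)C(=O)O[C@H]1C/C=C(/C)[C@@H](O)C[C@@H]2[C@@H](/C=C/1C)OC(=O)[C@@H]2C | target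

**Step count and risks**

Total step count: 24. Longest linear sequence: 21 steps (3 → 35 through steps 2–12 and 15–24).

Steps most likely to fail:

1. Step 21 (Proposed new method). Intermolecular coupling and oligomerisation may outrun the strained ten-membered closure, the aldehyde may simply be reduced or drift into conjugation, and closure through the other rotamer about C5–C6 (C6–H turned toward C15) would give the C3 epimer. Fallback with known chemistry, setting out from 26: hydrozirconation of the methyl alkyne with Cp2Zr(H)Cl (zirconium to the less hindered C4, syn) and iodinolysis should give the (E)-C4 iodoalkene F1. DDQ then gives the primary alcohol F2, and Dess–Martin oxidation the iodo aldehyde F3. An intramolecular Nozaki–Hiyama–Kishi reaction (CrCl2, cat. NiCl2, DMSO–THF, high dilution) forms the same C3–C4 bond and should give 30 together with its C3 epimer F4. F4 is oxidised (Dess–Martin) to the macrocyclic enone F5 and reduced with the (R)-CBS reagent, so the fallback comes back to the route at 30.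

2. Step 7. The magnesium γ-alkoxide may close onto the methyl ester before the quench, or the γ-hydroxy ester 14 may lactonise on isolation, and that material is lost to the oxidation. Fallback setting out from 12: Pinnick oxidation gives the C6 carboxylic acid F6; 1-chloro-N,N,2-trimethylprop-1-en-1-amine converts it under neutral conditions into the acid chloride F7; Stille acylation with tributyl(prop-1-yn-1-yl)stannane (Pd catalyst, THF) gives the ynone without an alkoxide ever being formed, and the route is rejoined at 15.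

3. Step 23. Lactone closure may stay incomplete under acid mild enough for the C3 allylic ester, and stronger acid risks ionisation of that ester or transannular cyclisation of the diene. Fallback setting out from 30, with the order of events changed: PPTS in methanol removes the TES ether to give the 3,6-diol ester F8, which can be driven to the lactone with CSA in warm toluene because no allylic ester is present yet, giving the 3-hydroxy lactone F9; Steglich esterification of F9 with 31 then returns to the route at 34.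

Further compounds
F1 | step 21 | (E)-C4 iodoalkene from 26 (iodine on C4, H on C5, C3 OPMB) | COc1ccc(COCC/C=C(/C)[C@@H](O[Si](C)(C)C(C)(C)C)C[C@H]([C@@H](/C=C(\C)I)O[Si](CC)(CC)CC)[C@@H](C)C(=O)OC)cc1
F2 | step 21 | C3 primary alcohol of the iodoalkene | OCC/C=C(/C)[C@@H](O[Si](C)(C)C(C)(C)C)C[C@H]([C@@H](/C=C(\C)I)O[Si](CC)(CC)CC)[C@@H](C)C(=O)OC
F3 | step 21 | C3 aldehyde of the iodoalkene | O=CC/C=C(/C)[C@@H](O[Si](C)(C)C(C)(C)C)C[C@H]([C@@H](/C=C(\C)I)O[Si](CC)(CC)CC)[C@@H](C)C(=O)OC
F4 | step 21 | C3 epimer (3R) of 30 | O[C@@H]1C/C=C(/C)[C@@H](O[Si](C)(C)C(C)(C)C)C[C@@H]([C@@H](C)C(=O)OC)[C@@H](/C=C/1C)O[Si](CC)(CC)CC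
F5 | step 21 | macrocyclic C3 ketone (enone) from F4 | O=C1C/C=C(/C)[C@@H](O[Si](C)(C)C(C)(C)C)C[C@@H]([C@@H](C)C(=O)OC)[C@@H](/C=C/1C)O[Si](CC)(CC)CC
F6 | step 7 | (2S,3R)-4-methoxy-2-{2-[(4-methoxybenzyl)oxy]ethyl}-3-methyl-4-oxobutanoic acid | COc1ccc(COCC[C@H](C(=O)O)[C@@H](C)C(=O)OC)cc1
F7 | step 7 | acid chloride of F6 | COc1ccc(COCC[C@H](C(Cl)=O)[C@@H](C)C(=O)OC)cc1
F8 | step 23 | 3,6-diol methyl ester from 30 (TES removed, 9-OTBS) | O[C@H]1C/C=C(/C)[C@@H](O[Si](C)(C)C(C)(C)C)C[C@@H]([C@@H](C)C(=O)OC)[C@@H](/C=C/1C)O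
F9 | step 23 | 3-hydroxy-9-OTBS-12,6-lactone | O[C@H]1C/C=C(/C)[C@@H](O[Si](C)(C)C(C)(C)C)C[C@@H]2[C@@H](/C=C/1C)OC(=O)[C@@H]2C
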